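## Retrosynthetic overview
1. Key disconnection: the alkyl C7–O bond of the inter-unit ester. This gives gliocladic acid (unit B, carboxylic acid nucleophile) and the spiro-epoxide of a protected seco-heptelidic acid (unit A, electrophile).
2. Unit B is made from the same epoxide by base-induced epoxide-to-allylic-alkoxide isomerisation and lactonisation, so one monomer serves both halves.
3. The epoxide comes from equatorial-face epoxidation of an exocyclic methylene, which comes from methylenation of a β-keto ester. The side chain comes from cross-metathesis of a C6 vinyl group with tert-butyl 2-(hydroxymethyl)acrylate.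
4. The β-keto ester comes from (R)-cryptone by anti vinyl 1,4-addition and enolate C-carboxylation. Cryptone comes from 3-methylbutanal and methyl vinyl ketone.
5. Ring order: cyclohexene ring (step 1), spiro-oxirane (step 6), butenolide of unit B (step 7). The two units are joined in the last-but-one step.

Assumption: the SMILES is read as drawn (unit A 1S,2S,3R,6S; unit B 4S,5R; both side-chain alkenes E); in the Why lines C1 = isopropyl-bearing carbon, C4 = oxygenated quaternary carbon, C5 = ring-carboxyl carbon, C6 = side-chain carbon, C7 = exocyclic CH2.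

## Route

Step 1
Reactants: 1 3-methylbutanal; 2 but-3-en-2-one
Product: 4 (4R)-4-(propan-2-yl)cyclohex-2-en-1-one, via keto aldehyde 3 (not isolated)
Conditions: (R)-2-[diphenyl(trimethylsilyloxy)methyl]pyrrolidine (5 mol%), ethyl 3,4-dihydroxybenzoate (20 mol%), neat, 4 °C, 36 h; then LiOH (0.2 equiv), iPrOH, rt
Reagents that add atoms: none
Why: Enamine-catalysed asymmetric Michael addition, in which the bulky diarylprolinol ether shields one enamine face so that the (R)-catalyst gives (R)-3 and thereby sets C1, followed by an intramolecular aldol condensation that does not touch this centre.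

Step 2
Reactants: 4 (R)-cryptone; 5 vinylmagnesium bromide
Product: 7 tert-butyl (1S,2R,3R)-2-ethenyl-6-oxo-3-(propan-2-yl)cyclohexane-1-carboxylate, via bromomagnesium enolate 6 (not isolated)
Conditions: 5 (1.3 equiv), CuBr·SMe2 (10 mol%), THF, −78 → −40 °C; then tert-butyl 1H-imidazole-1-carboxylate (1.5 equiv), −78 °C → rt; aq. work-up
Reagents that add atoms: tert-butyl 1H-imidazole-1-carboxylate, CC(C)(C)OC(=O)n1ccnc1
Why: Copper-catalysed 1,4-addition of the Grignard reagent occurs anti to the C1 isopropyl group and sets C6 trans, and the regiodefined magnesium enolate is then C-carboxylated (Mander-type enolate acylation, where O-acylation is reversible with imidazolide as leaving group and the chelated β-keto ester enolate is the sink), so that C5 settles on work-up as the equatorial all-trans epimer.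

Step 3
Reactants: 7 β-keto ester
Product: 8 tert-butyl (1S,2R,3R)-2-ethenyl-6-methylidene-3-(propan-2-yl)cyclohexane-1-carboxylate
Conditions: Zn, CH2Br2, TiCl4 (reagent pre-aged in THF, 5 °C, 3 d), CH2Cl2, 0 °C → rt
Reagents that add atoms: dibromomethane, BrCBr
Why: Takai–Lombardo methylenation uses a non-basic gem-dimetallic reagent that converts enolisable ketones in the presence of esters, where a Wittig ylide would only deprotonate the β-keto ester, and no stereocentre is touched.

Step 4
Reactants: 9 tert-butyl acrylate; 10 formaldehyde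
Product: 11 tert-butyl 2-(hydroxymethyl)prop-2-enoate
Conditions: 37% aq. formaldehyde, DABCO (0.5 equiv), 1,4-dioxane/H2O 1:1, rt
Reagents that add atoms: none
Why: Morita–Baylis–Hillman reaction of an acrylate with formaldehyde, with no stereocentre formed.

Step 5
Reactants: 8 diene ester; 11 tert-butyl 2-(hydroxymethyl)prop-2-enoate (4 equiv)
Product: 12 tert-butyl (1S,2S,3R)-2-[(1E)-3-tert-butoxy-2-(hydroxymethyl)-3-oxoprop-1-en-1-yl]-6-methylidene-3-(propan-2-yl)cyclohexane-1-carboxylate
Conditions: second-generation Hoveyda–Grubbs catalyst (2 × 5 mol%), 1,4-benzoquinone (10 mol%), toluene, 80 °C, argon sparge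
Reagents that add atoms: none
Why: Cross-metathesis of the terminal vinyl group with a 1,1-disubstituted acrylate that cannot homodimerise, in which the hindered exocyclic methylene stays a spectator, benzoquinone suppresses alkene migration, and thermodynamic control places the ring carbon trans to the ester (E, ring cis to CH2OH) as with methacrylates.

Step 6
Reactants: 12 methylidene diester
Product: 13 tert-butyl (3S,4S,5S,6R)-5-[(1E)-3-tert-butoxy-2-(hydroxymethyl)-3-oxoprop-1-en-1-yl]-6-(propan-2-yl)-1-oxaspiro[2.5]octane-4-carboxylate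
Conditions: PhCN (5 equiv), 35% aq. H2O2 (5 equiv), KHCO3 (0.5 equiv), MeOH, rt, 36 h
Reagents that add atoms: hydrogen peroxide, OO
Why: Payne epoxidation, whose bulky peroxybenzimidic acid attacks methylenecyclohexanes from the equatorial face (opposite to small peracids), a bias reinforced here by the tert-butoxy group of the C5 ester over the axial face, so that oxygen ends equatorial and C7 axial (C4 set as S), while the electron-poor enoate does not react and the minor epimer is removed by chromatography.

Step 7
Reactants: 13 spiro-epoxide (about half of the material)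
Product: 16 gliocladic acid, via hydroxy enoate 14 (not isolated), via butenolide tert-butyl ester 15 (not isolated)
Conditions: KOtBu (0.3 equiv), THF, −20 → 0 °C; then TFA/CH2Cl2 1:3, rt
Reagents that add atoms: none
Why: Base-induced isomerisation of a β,γ-epoxy ester to a γ-hydroxy enoate (E1cB) gives 14, whose ring-locked Z alkoxide lactonises on the C5 ester to butenolide 15 with regeneration of tert-butoxide (C4 and C5 become sp2, C1 and C6 are kept), and acidolysis of the remaining tert-butyl ester frees the acid.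

Step 8
Reactants: 13 spiro-epoxide; 16 gliocladic acid (1.1 equiv)
Product: 17 di-tert-butyl ester of the target
Conditions: Cr(salen)Cl (5 mol%; salen = dianion of N,N′-bis(3,5-di-tert-butylsalicylidene)ethane-1,2-diamine), iPr2NEt (10 mol%), tBuOMe (2 M), 35 °C, 24–48 h
Reagents that add atoms: none
Why: Proposed new method: 16 and the catalytic amine load the catalyst as Cr(salen)(O2CR), a second trivalent chromium centre binds the epoxide oxygen of 13, the bound carboxylate is delivered by SN2 attack to the unsubstituted C7 (the C4–O bond is untouched, so C4 is retained), and protonolysis of the chromium alkoxide by a further molecule of 16 closes the cycle; the medium stays near neutral, C5–H is antiperiplanar to C4–C7 rather than to C4–O so E1cB isomerisation is slow, and the far less acidic allylic hydroxyls do not load onto the metal; the closest known reactions are the cooperative salen–metal opening of meso and monosubstituted epoxides by benzoic acid and the salen–chromium azidolysis of 2,2-disubstituted epoxides, whereas a carboxylic acid opening of a 2,2-disubstituted spiro β,γ-epoxy ester as a 1:1 fragment coupling has not been shown.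

Step 9
Reactants: 17 di-tert-butyl ester
Product: 18 target CNP0071646.2
Conditions: TFA/CH2Cl2 1:4, 0 °C → rt, 2 h; then aq. NaHCO3 (cleaves adventitious trifluoroacetates), acidify to pH 3
Reagents that add atoms: none
Why: Acidolysis of both tert-butyl esters with loss of isobutene leaves the neopentyl-type enoate ester, the butenolide and the tertiary alcohol intact, because ionisation at C4 is disfavoured by the flanking acyloxymethyl and carboxyl groups, and no stereocentre is touched.

## Compound list
1 | 3-methylbutanal | CC(C)CC=O | starting material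
2 | but-3-en-2-one (methyl vinyl ketone) | CC(=O)C=C | starting material
3 | (2R)-5-oxo-2-(propan-2-yl)hexanal | CC(C)[C@@H](CCC(C)=O)C=O | intermediate
4 | (4R)-4-(propan-2-yl)cyclohex-2-en-1-one, (R)-cryptone | CC(C)[C@H]1CCC(=O)C=C1 | intermediate
5 | vinylmagnesium bromide | C=C[Mg]Br | starting material
6 | bromomagnesium enolate of (3R,4R)-3-ethenyl-4-(propan-2-yl)cyclohexan-1-one, enolate C=C toward the vinyl-bearing carbon | CC(C)[C@H]1CCC(O[Mg]Br)=C[C@@H]1C=C | intermediate
7 | tert-butyl (1S,2R,3R)-2-ethenyl-6-oxo-3-(propan-2-yl)cyclohexane-1-carboxylate (all-trans, all-equatorial) | CC(C)[C@H]1CCC(=O)[C@@H](C(=O)OC(C)(C)C)[C@@H]1C=C | intermediate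
8 | tert-butyl (1S,2R,3R)-2-ethenyl-6-methylidene-3-(propan-2-yl)cyclohexane-1-carboxylate | CC(C)[C@H]1CCC(=C)[C@@H](C(=O)OC(C)(C)C)[C@@H]1C=C | intermediate
9 | tert-butyl acrylate | C=CC(=O)OC(C)(C)C | starting material
10 | formaldehyde | C=O | starting material
11 | tert-butyl 2-(hydroxymethyl)prop-2-enoate | C=C(CO)C(=O)OC(C)(C)C | intermediate
12 | tert-butyl (1S,2S,3R)-2-[(1E)-3-tert-butoxy-2-(hydroxymethyl)-3-oxoprop-1-en-1-yl]-6-methylidene-3-(propan-2-yl)cyclohexane-1-carboxylate | CC(C)[C@H]1CCC(=C)[C@@H](C(=O)OC(C)(C)C)[C@@H]1/C=C(\CO)C(=O)OC(C)(C)C | intermediate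
13 | tert-butyl (3S,4S,5S,6R)-5-[(1E)-3-tert-butoxy-2-(hydroxymethyl)-3-oxoprop-1-en-1-yl]-6-(propan-2-yl)-1-oxaspiro[2.5]octane-4-carboxylate (epoxide O equatorial, CH2 axial) | CC(C)[C@H]1CC[C@@]2(CO2)[C@@H](C(=O)OC(C)(C)C)[C@@H]1/C=C(\CO)C(=O)OC(C)(C)C | intermediate
14 | tert-butyl (5R,6S)-6-[(1E)-3-tert-butoxy-2-(hydroxymethyl)-3-oxoprop-1-en-1-yl]-2-(hydroxymethyl)-5-(propan-2-yl)cyclohex-1-ene-1-carboxylate | CC(C)[C@H]1CCC(CO)=C(C(=O)OC(C)(C)C)[C@@H]1/C=C(\CO)C(=O)OC(C)(C)C | intermediate
15 | tert-butyl (2E)-2-(hydroxymethyl)-3-[(4S,5R)-3-oxo-5-(propan-2-yl)-1,3,4,5,6,7-hexahydro-2-benzofuran-4-yl]prop-2-enoate | CC(C)[C@H]1CCC2=C(C(=O)OC2)[C@@H]1/C=C(\CO)C(=O)OC(C)(C)C | intermediate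
16 | (2E)-2-(hydroxymethyl)-3-[(4S,5R)-3-oxo-5-(propan-2-yl)-1,3,4,5,6,7-hexahydro-2-benzofuran-4-yl]prop-2-enoic acid (gliocladic acid) | CC(C)[C@H]1CCC2=C(C(=O)OC2)[C@@H]1/C=C(\CO)C(=O)O | intermediate
17 | di-tert-butyl ester of 18 (ring C1 carboxylate and unit A side-chain carboxylate as tert-butyl esters; 1S,2S,3R,6S in unit A, 4S,5R in unit B, both alkenes E) | CC(C)[C@H]1CC[C@@](O)(COC(=O)/C(=C/[C@H]2C3=C(CC[C@@H]2C(C)C)COC3=O)CO)[C@@H](C(=O)OC(C)(C)C)[C@@H]1/C=C(\CO)C(=O)OC(C)(C)C | intermediate
18 | (1S,2S,3R,6S)-2-[(1E)-2-carboxy-3-hydroxyprop-1-en-1-yl]-6-hydroxy-6-({[(2E)-2-(hydroxymethyl)-3-[(4S,5R)-3-oxo-5-(propan-2-yl)-1,3,4,5,6,7-hexahydro-2-benzofuran-4-yl]prop-2-enoyl]oxy}methyl)-3-(propan-2-yl)cyclohexane-1-carboxylic acid | CC(C)[C@H]1CC[C@@](O)(COC(=O)/C(=C/[C@H]2C3=C(CC[C@@H]2C(C)C)COC3=O)CO)[C@@H](C(=O)O)[C@@H]1/C=C(\CO)C(=O)O | target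

## Step count
- Total step count: 9.
- Longest linear sequence: 8 (steps 1, 2, 3, 5, 6, 7, 8, 9).
- Monomer of roughly 90–95% ee is upgraded at step 8. The heterochiral dimer is a separable diastereomer.

## Three steps most likely to fail

**Step 8 (the new coupling).** The catalyst may not activate the hindered 2,2-disubstituted epoxide, or 13 may isomerise. The fallback makes the same ester from the acyl side with known reactions. It sets out from 12 and 16 and comes back at 17.
- Silylation of 12 (TBSCl, imidazole) gives the side-chain TBS ether F1.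
- OsO4 (cat.)/NMO dihydroxylates its exocyclic alkene from the equatorial face to the diol F2.
- 16 is silylated twice to the silyl ether silyl ester F3, and K2CO3 in aqueous MeOH cleaves the silyl ester to the O-TBS acid F4.
- Yamaguchi esterification (2,4,6-trichlorobenzoyl chloride, Et3N, then DMAP) of the primary C7 hydroxyl of F2 with F4 gives the bis-TBS ester F5.
- HF·pyridine removes both silyl groups to give 17.

**Step 5 (cross-metathesis to a trisubstituted alkene at a vinyl group flanked by two substituents).** The fallback builds the side chain in stages from the much better monosubstituted partner. It sets out from 8 and 9 and comes back at 12.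
- Cross-metathesis of 8 with 9 gives the E-enoate F6.
- Conjugate addition of lithium thiophenolate (PhSLi), with trapping of the ester enolate by monomeric formaldehyde (tandem Michael–aldol), gives the β-phenylthio α-hydroxymethyl ester F7.
- mCPBA (1 equiv, −78 °C, sulfide much faster than the alkenes) gives the sulfoxide F8.
- Thermal syn-elimination (toluene, 90 °C, CaCO3) gives 12 after separation of alkene isomers.

**Step 6 (facial selectivity at C4).** If the Payne reagent gives a poor ratio, oxygen is delivered by a reagent with a stronger equatorial preference and the ring is closed afterwards. The fallback sets out from 12 and comes back at 13.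
- OsO4 (cat.)/NMO attacks only the electron-rich exocyclic alkene from the equatorial face to give the triol F9.
- Bu2SnO (cat.), TsCl and Et3N sulfonylate selectively the primary hydroxyl of the chelating 1,2-diol to give the tosylate F10.
- K2CO3 in MeOH at 0 °C closes the epoxide with retention at C4 to give 13.

Further compounds
F1 | step 8 | TBS ether of 12, tert-butyl (1S,2S,3R)-2-[(1E)-3-tert-butoxy-2-{[(tert-butyldimethylsilyl)oxy]methyl}-3-oxoprop-1-en-1-yl]-6-methylidene-3-(propan-2-yl)cyclohexane-1-carboxylate | CC(C)[C@H]1CCC(=C)[C@@H](C(=O)OC(C)(C)C)[C@@H]1/C=C(\CO[Si](C)(C)C(C)(C)C)C(=O)OC(C)(C)C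
F2 | step 8 | (1S,2S,3R,6S)-6-hydroxy-6-(hydroxymethyl) diol derived from F1 (tertiary OH equatorial, CH2OH axial) | CC(C)[C@H]1CC[C@@](O)(CO)[C@@H](C(=O)OC(C)(C)C)[C@@H]1/C=C(\CO[Si](C)(C)C(C)(C)C)C(=O)OC(C)(C)C
F3 | step 8 | tert-butyldimethylsilyl ester of O-TBS gliocladic acid | CC(C)[C@H]1CCC2=C(C(=O)OC2)[C@@H]1/C=C(\CO[Si](C)(C)C(C)(C)C)C(=O)O[Si](C)(C)C(C)(C)C
F4 | step 8 | O-TBS gliocladic acid | CC(C)[C@H]1CCC2=C(C(=O)OC2)[C@@H]1/C=C(\CO[Si](C)(C)C(C)(C)C)C(=O)O
F5 | step 8 | bis-TBS ether of 17 | CC(C)[C@H]1CC[C@@](O)(COC(=O)/C(=C/[C@H]2C3=C(CC[C@@H]2C(C)C)COC3=O)CO[Si](C)(C)C(C)(C)C)[C@@H](C(=O)OC(C)(C)C)[C@@H]1/C=C(\CO[Si](C)(C)C(C)(C)C)C(=O)OC(C)(C)C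
F6 | step 5 | tert-butyl (1S,2R,3R)-2-[(1E)-3-tert-butoxy-3-oxoprop-1-en-1-yl]-6-methylidene-3-(propan-2-yl)cyclohexane-1-carboxylate | CC(C)[C@H]1CCC(=C)[C@@H](C(=O)OC(C)(C)C)[C@@H]1/C=C/C(=O)OC(C)(C)C
F7 | step 5 | β-phenylthio α-hydroxymethyl ester from F6 (mixture at the two new side-chain centres) | CC(C)[C@H]1CCC(=C)[C@@H](C(=O)OC(C)(C)C)[C@@H]1C(Sc2ccccc2)C(CO)C(=O)OC(C)(C)C
F8 | step 5 | sulfoxide of F7 (mixture at sulfur and the two side-chain centres) | CC(C)[C@H]1CCC(=C)[C@@H](C(=O)OC(C)(C)C)[C@@H]1C(S(=O)c2ccccc2)C(CO)C(=O)OC(C)(C)C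
F9 | step 6 | triol, (1S,2S,3R,6S)-6-hydroxy-6-(hydroxymethyl) derivative of 12 | CC(C)[C@H]1CC[C@@](O)(CO)[C@@H](C(=O)OC(C)(C)C)[C@@H]1/C=C(\CO)C(=O)OC(C)(C)C
F10 | step 6 | primary C7 p-toluenesulfonate of F9 | CC(C)[C@H]1CC[C@@](O)(COS(=O)(=O)c2ccc(C)cc2)[C@@H](C(=O)OC(C)(C)C)[C@@H]1/C=C(\CO)C(=O)OC(C)(C)C
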